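**Assumption:** the target is achiral (no stereocentre, no stereogenic double bond), so "single enantiomer" is read as the one constitution given.

## Retrosynthetic overview

1. Target 4 ⇒ (Z)-enol ester 3 by hydrogenation of the C=C bond.
2. 3 ⇒ docosanoic acid 1 + phenylacetylene 2: the ester O–C(alkyl) bond is made as a vinyl C–O bond by Ru-catalysed anti-Markovnikov addition of the acid O–H across the terminal alkyne. This replaces the usual acylation of 2-phenylethanol.
3. No ring is formed; the benzene ring is bought with 2. No stereocentre is set; the Z geometry of 3 is transient and erased in step 2.
4. Overall C22H44O2 + C8H6 + H2 → C30H52O2: every atom of both building blocks ends up in the target.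

## Route

Step 1
Reactants: 1 docosanoic acid (behenic acid, 1.0 equiv); 2 phenylacetylene (1.5 equiv)
Product: 3 (Z)-2-phenylethenyl docosanoate
Conditions: [RuCl2(p-cymene)]2 (1 mol%), P(4-ClC6H4)3 (3 mol%), DMAP (4 mol%), toluene, 60 °C, 16 h, Ar; evaporate excess 2, short silica plug (hexanes/EtOAc 98:2)
Reagents that add atoms: none
Why: Ru-catalysed anti-Markovnikov hydro-oxycarbonylation of a terminal alkyne (Dixneuf–Goossen enol ester synthesis): the alkyne rearranges on Ru(II) to a vinylidene, the DMAP-generated docosanoate attacks its electrophilic α-carbon (the former terminal CH), and protonolysis of the Ru–alkenyl gives the Z-enol ester with oxygen on the terminal carbon; it is a pure addition with no co-product, no stereocentre is formed, and the alkene geometry does not matter because step 2 removes it.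

Step 2
Reactants: 3 (Z)-2-phenylethenyl docosanoate
Product: 4 2-phenylethyl docosanoate (phenylethyl n-docosanoate)
Conditions: H2 (1 atm), 5% Pd/C (2 mol% Pd), EtOAc, 25–35 °C, 3 h; filter through Celite, recrystallise from acetone
Reagents that add atoms: none
Why: Heterogeneous catalytic hydrogenation (syn addition of H2 on Pd) of the conjugated enol-ester C=C is much faster than arene or ester reduction at 1 atm and room temperature, the product has no benzylic C–O bond to hydrogenolyse, and no stereocentre is created; any trace of the Markovnikov isomer (1-phenylvinyl ester) would be reduced to a benzylic ester and hydrogenolysed to 1, which a bicarbonate wash removes.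

## Compound list

1 | docosanoic acid (behenic acid) | CCCCCCCCCCCCCCCCCCCCCC(=O)O | starting material
2 | phenylacetylene (ethynylbenzene) | C#Cc1ccccc1 | starting material
3 | (Z)-2-phenylethenyl docosanoate ((Z)-styryl docosanoate) | CCCCCCCCCCCCCCCCCCCCCC(=O)O/C=C\c1ccccc1 | intermediate
4 | 2-phenylethyl docosanoate (phenylethyl n-docosanoate) | CCCCCCCCCCCCCCCCCCCCCC(=O)OCCc1ccccc1 | target

## Step count and risk

Total step count: 2. Longest linear sequence: 2.

The route has only two steps, so both are ranked; there is no third step to name.

**Most at risk: step 1.** Possible failures are erosion of regioselectivity toward the Markovnikov 1-phenylvinyl ester, Ru-catalysed head-to-head dimerisation of 2 to enynes, and sluggish reaction of the waxy C22 acid. The fallback sets out from 1 and comes back to the route at 4, bypassing 3 and step 2. Docosanoic acid 1 is neutralised with CsOH·H2O (1.0 equiv, MeOH/THF, evaporated to dryness) to give cesium docosanoate F1. This is O-alkylated with (2-bromoethyl)benzene (BrCCc1ccccc1, 1.2 equiv) in DMF at 60 °C. The weakly basic cesium carboxylate displaces the primary bromide by SN2 with little E2 to styrene, forming the alkyl C–O bond and delivering 4 directly.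

**Second: step 2.** Possible failures are hydrogenolysis of the vinylic C–O bond (giving 1 and ethylbenzene) and poisoning of Pd by Ru or phosphine residues carried over from step 1. The fallback sets out from 3 and comes back to the route at 4, and uses no reduction at all. Compound 3 is used as an irreversible enol-ester acyl donor: with 2-phenylethanol (OCCc1ccccc1, 1.2 equiv) and immobilised Candida antarctica lipase B (Novozym 435) in toluene at 50 °C, the docosanoyl group is transferred to the alcohol to give 4. The released enol tautomerises to phenylacetaldehyde, which makes the transfer irreversible and is removed by a bisulfite wash. This path makes no compound outside the list, entered below as none F0.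

## Further compounds

F1 | step 1 | cesium docosanoate | CCCCCCCCCCCCCCCCCCCCCC(=O)[O-].[Cs+]
F0 | step 2 | none | none
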